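Ring A is first cut back by one carbon (C10, put in later by dibromocarbene) to a spirocyclopentene; that ring is then opened at C6–C11 and C9=C11, which leaves a monocyclic ionone ketone and a one-carbon carbene unit. In the key step lithiated trimethylsilyldiazomethane converts the C9 ketone into an alkylidene carbene whose carbon C11 inserts into the C6–H bond of ring B with retention, closing the five-membered ring and fixing the spiro centre in one operation. The feature exploited is that tertiary, allylic C6–H, the only C–H 1,5 to C11, between the C1=C2 alkene and the C5 gem-dimethyl carbon. The precursor is (6S)-3-hydroxy-7,8-dihydro-α-ionone, which already holds the C3 oxygen.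

Key step: step 6

Numbering: ring B is C1 (methyl-bearing alkene carbon), C2, C3 (carbinol), C4 (CHBr), C5 (CMe2), C6 (spiro); ring A is C6, C7, C8, C9 (methyl-bearing), C10 (CBr), C11.
Target: C3–OH and C4–Br are trans, C4–Br lies on the face of ring B that carries C11; (3S,4S,6S) in this numbering.
Design remark: the C3 oxygen is put on α-ionone before the key step and rides through as a spectator (alkoxide, then pivalate). Ring B alkene is thereby deactivated when dibromocarbene is added, and no late allylic oxidation has to choose between the two rings.
Remark: 9, 10, 13–16 and 18–20 are mixtures of C3 epimers, and 19 is also a mixture of allylic bromide isomers; steps 8 and 9 remove these elements, so the SMILES leave them open.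
Remark: the less soluble carbazone pairs (S)-α-ionone with one enantiomer of the menthyl reagent, to be established on the first run.

Step 1
Reactants: 1 menthyl chloroformate; 2 hydrazine hydrate
Product: 3 menthyl carbazate
Conditions: N2H4·H2O (3 equiv), Et2O, 0 °C
Reagents that add atoms: hydrazine (from 2), NN
Why: acyl substitution of the chloroformate by hydrazine (carbazate formation) should be clean at 0 °C, the excess hydrazine taking up HCl and the menthyl stereocentres staying untouched.

Step 2
Reactants: 4 (±)-α-ionone; 3 menthyl carbazate (enantiomer chosen for the required C6 configuration)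
Product: 5 (S)-α-ionone menthyl carbazone (single diastereomer)
Conditions: 3 (1 equiv), AcOH (cat.), EtOH, 60 °C; fractional crystallisation from EtOH
Reagents that add atoms: menthyl carbazate, CC(C)C1CCC(C)CC1OC(=O)NN
Why: carbazone (acyl hydrazone) condensation turns the enantiomers of 4 into diastereomers of different solubility, so classical resolution by fractional crystallisation should deliver the derivative of the (S)-ketone, the C6 configuration being selected and not created here.

Step 3
Reactants: 5 (S)-α-ionone menthyl carbazone
Product: 6 (S)-α-ionone
Conditions: pyruvic acid, NaOAc, AcOH–H2O, 40 °C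
Reagents that add atoms: water, O
Why: hydrazone exchange (transhydrazonation) onto the more electrophilic pyruvic acid in buffered aqueous acetic acid should free the enone under conditions too mild to move the C1=C2 bond into conjugation or to epimerise C6.

Step 4
Reactants: 6 (S)-α-ionone
Product: 7 (S)-3-oxo-α-ionone
Conditions: CrO3, 3,5-dimethylpyrazole, CH2Cl2, −20 °C
Reagents that add atoms: chromium trioxide, O=[Cr](=O)=O
Why: allylic C–H oxidation with the chromium trioxide–3,5-dimethylpyrazole complex should attack the ring methylene C3 next to the electron-rich C1=C2 bond (the side-chain alkene is a deactivated enone), and the cold, non-basic medium should keep the now doubly vinylogous C6–H from enolising.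

Step 5
Reactants: 7 (S)-3-oxo-α-ionone
Product: 10 (6S)-3-hydroxy-7,8-dihydro-α-ionone (C3 epimers), via triethylsilyl enol ether 8 (not isolated), via hydroxy silyl enol ether 9 (not isolated)
Conditions: Et3SiH, RhCl(PPh3)3 (cat.), PhMe, 50 °C; then i-Bu2AlH, PhMe, −78 °C; then K2CO3, MeOH, rt
Reagents that add atoms: none
Why: rhodium-catalysed 1,4-hydrosilylation should pick the β-monosubstituted side-chain enone over the β,β-disubstituted ring enone and at the same time masks C9=O as its silyl enol ether, so that i-Bu2AlH reduces only the ring ketone (1,2-reduction) before methanolysis frees the methyl ketone; the new C3 centre need not be controlled because step 9 erases it.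

Step 6
Reactants: 10 (6S)-3-hydroxy-7,8-dihydro-α-ionone; 11 trimethylsilyldiazomethane; 12 pivaloyl chloride
Product: 16 spirodienyl pivalate, via lithium alkoxide diazoalkene 13 (not isolated), via lithium alkoxide alkylidene carbene 14 (not isolated), via spirodienol lithium alkoxide 15 (not isolated)
Conditions: Me3SiCHN2 (2.4 equiv), n-BuLi (2.3 equiv), THF, −78 °C; then 10, −78 °C to rt; then t-BuCOCl (3 equiv), 0 °C to rt
Reagents that add atoms: trimethylsilyldiazomethane (supplies C11), C[Si](C)(C)C=[N+]=[N-]; pivaloyl chloride, CC(C)(C)C(=O)Cl
Why: The first equivalent of lithiated trimethylsilyldiazomethane deprotonates the C3 hydroxyl, the second adds to the C9 ketone, Peterson-type loss of Me3SiOLi gives diazoalkene 13, and loss of N2 gives alkylidene carbene 14, whose carbon C11 inserts into the C6–H bond. The closest known reaction type is the 1,5 C–H insertion of alkylidene carbenes generated from ketones with lithiated trimethylsilyldiazomethane. The spirocyclopentene (C6, C7, C8, C9, C11) closes by concerted 1,5 insertion through a five-membered transition structure. The spiro centre C6 is controlled by the substrate: insertion is stereoretentive, so the (S) configuration of C6 in 10 places C11 on the face of ring B that held the hydrogen. The step needs insertion to beat addition to the C1=C2 alkene and 1,2-alkyl shift to an alkyne, and this should be secured because C6–H is the only C–H at the 1,5 distance, is tertiary and allylic (hydridic), and addition to C1=C2 would build a strained alkylidenecyclopropane with a bridgehead double bond. The lithium alkoxide 15 left at the end is acylated in the flask with an excess of pivaloyl chloride (part of which is consumed by Me3SiOLi), because the pivalate is what deactivates ring B alkene in step 7.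

Step 7
Reactants: 16 spirodienyl pivalate; 17 bromoform
Product: 19 ring-expanded allylic dibromide pivalate, via dibromocyclopropane 18 (not isolated)
Conditions: CHBr3 (1.3 equiv), KOt-Bu, pentane, −30 to 0 °C; then filtration from the potassium salts, PhMe, 80 °C
Reagents that add atoms: bromoform (supplies C10 and both bromines), BrC(Br)Br
Why: dibromocarbene [2+1] cycloaddition should prefer the C9=C11 alkene because ring B alkene carries the electron-withdrawing, bulky allylic pivalate on C3, and the strained 6,6-dibromobicyclo[3.1.0]hexane 18, freed from base, should then undergo thermal disrotatory electrocyclic opening with loss of the endo bromide to a 2-bromocyclohexenyl cation that bromide recaptures, which places C10 with its bromine between C9 and C11.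

Step 8
Reactants: 19 ring-expanded allylic dibromide pivalate
Product: 20 bromo dienol
Conditions: LiAlH4, Et2O, 0 °C to rt
Reagents that add atoms: none
Why: hydride substitution of the allylic bromide, as in the known reduction of 2,3-dibromocycloalkenes to 1-bromocycloalkenes (SN2 at C11, or SN2′ on the tertiary C9 isomer with which it equilibrates), should put hydrogen on the less substituted terminus C11 and leave the tetrasubstituted C9=C10 bond, at a temperature where the vinyl bromide is inert, while the same reagent cleaves the pivalate reductively.

Step 9
Reactants: 20 bromo dienol
Product: 21 bromo enone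
Conditions: MnO2, CH2Cl2, rt
Reagents that add atoms: none
Why: manganese dioxide oxidation is selective for the allylic alcohol and should convert both C3 epimers into one enone without touching the vinyl bromide.

Step 10
Reactants: 21 bromo enone
Product: 23 (4S)-4-bromo enone, via trimethylsilyl dienol ether 22 (not isolated)
Conditions: LiN(SiMe3)2, Me3SiCl, THF, −78 °C; then NBS, THF, −78 to 0 °C
Reagents that add atoms: N-bromosuccinimide, O=C1CCC(=O)N1Br
Why: kinetic α′-deprotonation at C4 (cross-conjugated enolate, as with isophorone) and electrophilic bromination of the silyl dienol ether should install bromine at C4 under substrate control from C6, bromine entering axially past one of the two ring A arms and expected to choose the face of C11, whose neighbour C10 is planar and holds its substituents away from ring B, over the face of the C7–C8 bridge; C5 is quaternary, so the product cannot lose HBr.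

Step 11
Reactants: 23 (4S)-4-bromo enone
Product: 24 target bromohydrin
Conditions: Al(Oi-Pr)3, i-PrOH–acetone (20:1), PhMe, 60 °C
Reagents that add atoms: none
Why: Meerwein–Ponndorf–Verley reduction, the classical non-basic reduction of α-bromo ketones, is reversible in the presence of acetone, so C3 should be set under thermodynamic control in favour of the trans bromohydrin (OH pseudo-equatorial, Br equatorial), its cis epimer having to hold OH syn-axial to the axial C5 methyl or Br syn-axial to C11, whereas kinetic hydrides such as NaBH4–CeCl3 would be steered to the wrong face by that axial methyl.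

Compound list
1 | menthyl chloroformate (one enantiomer; menthyl stereochemistry not shown in any SMILES) | CC(C)C1CCC(C)CC1OC(=O)Cl | starting material
2 | hydrazine hydrate | NN.O | starting material
3 | menthyl carbazate (menthyl hydrazinecarboxylate) | CC(C)C1CCC(C)CC1OC(=O)NN | intermediate
4 | (±)-α-ionone, racemic (E)-4-(2,6,6-trimethylcyclohex-2-en-1-yl)but-3-en-2-one | CC1=CCCC(C)(C)C1/C=C/C(C)=O | starting material
5 | (S)-α-ionone menthyl carbazone, (E)-hydrazone, ring carbon C6 (S), less soluble diastereomer | CC(C)C1CCC(C)CC1OC(=O)N/N=C(C)/C=C/[C@@H]1C(C)=CCCC1(C)C | intermediate
6 | (S)-α-ionone | CC1=CCCC(C)(C)[C@@H]1/C=C/C(C)=O | intermediate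
7 | (S)-3-oxo-α-ionone, (E)-4-[(1S)-2,6,6-trimethyl-4-oxocyclohex-2-en-1-yl]but-3-en-2-one | CC1=CC(=O)CC(C)(C)[C@@H]1/C=C/C(C)=O | intermediate
8 | triethylsilyl enol ether of the side-chain ketone of 7 (C8=C9, E/Z open), ring enone intact, C6 (S); not isolated | CC1=CC(=O)CC(C)(C)[C@@H]1CC=C(C)O[Si](CC)(CC)CC | intermediate
9 | C3 alcohol of 8 (C3 epimers), C6 (S); not isolated | CC1=CC(O)CC(C)(C)[C@@H]1CC=C(C)O[Si](CC)(CC)CC | intermediate
10 | (6S)-3-hydroxy-7,8-dihydro-α-ionone, 4-[(1S)-4-hydroxy-2,6,6-trimethylcyclohex-2-en-1-yl]butan-2-one, C3 epimers; key-step precursor | CC1=CC(O)CC(C)(C)[C@@H]1CCC(C)=O | intermediate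
11 | trimethylsilyldiazomethane | C[Si](C)(C)C=[N+]=[N-] | starting material
12 | pivaloyl chloride | CC(C)(C)C(=O)Cl | starting material
13 | lithium alkoxide of the diazoalkene from 10 (C9=C11=N2), C6 (S); not isolated | CC1=CC(O[Li])CC(C)(C)[C@@H]1CCC(C)=C=[N+]=[N-] | intermediate
14 | lithium alkoxide of the alkylidene carbene (C9=C11:), C6 (S); not isolated | CC1=CC(O[Li])CC(C)(C)[C@@H]1CCC(C)=[C] | intermediate
15 | lithium alkoxide of (5R)-2,6,10,10-tetramethylspiro[4.5]deca-1,6-dien-8-ol, key-step product, C11 on the ring B face that held H in 10; not isolated | CC1=CC(O[Li])CC(C)(C)[C@]12CCC(C)=C2 | intermediate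
16 | (5R)-2,6,10,10-tetramethylspiro[4.5]deca-1,6-dien-8-yl pivalate | CC1=CC(OC(=O)C(C)(C)C)CC(C)(C)[C@]12CCC(C)=C2 | intermediate
17 | bromoform | BrC(Br)Br | starting material
18 | dibromocyclopropane adduct of 16 across C9=C11 (CBr2 = C10), spiro centre as in 15; not isolated | CC1=CC(OC(=O)C(C)(C)C)CC(C)(C)[C@]12CCC3(C)C2C3(Br)Br | intermediate
19 | ring-expanded allylic dibromide: ring A six-membered with C9=C10(Br) and C11–Br (drawn isomer; its C9-bromo allylic isomer may accompany it), C3 pivalate, spiro centre as in 15 | CC1=CC(OC(=O)C(C)(C)C)CC(C)(C)[C@]12CCC(C)=C(Br)C2Br | intermediate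
20 | bromo dienol: ring A 2-bromo-1-methylcyclohexene (C9=C10, C11H2), ring B allylic alcohol at C3 (epimers), spiro centre as in 15 | CC1=CC(O)CC(C)(C)[C@]12CCC(C)=C(Br)C2 | intermediate
21 | bromo enone: ring B C1=C2–C3=O, ring A as in 20 | CC1=CC(=O)CC(C)(C)[C@]12CCC(C)=C(Br)C2 | intermediate
22 | trimethylsilyl dienol ether of 21 (C1=C2 and C3=C4); not isolated | CC1=CC(O[Si](C)(C)C)=CC(C)(C)[C@]12CCC(C)=C(Br)C2 | intermediate
23 | (4S,6S)-4-bromo enone: C4–Br on the ring B face that carries C11 | CC1=CC(=O)[C@@H](Br)C(C)(C)[C@]12CCC(C)=C(Br)C2 | intermediate
24 | target, (3S,4S,6S): C3–OH trans to C4–Br, C4–Br syn to C11, ring A vinyl bromide at C10 | CC1=C[C@H](O)[C@@H](Br)C(C)(C)[C@]12CCC(C)=C(Br)C2 | target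

Total step count: 11. Longest linear sequence: 11 steps (steps 1 to 11, from menthyl chloroformate 1 through the resolving agent 3, which is consumed in step 2).

Steps most likely to fail

Step 10. The risk is poor facial selectivity in the bromination at C4, because the two faces of ring B differ only through the remote parts of the two ring A arms on C6. The fallback sets out from 21 and comes back at 23, and it moves the stereodetermining event from C–Br formation to C–H formation. Exhaustive bromination (two rounds of LiN(SiMe3)2, Me3SiCl, NBS) gives the 4,4-dibromo enone F1. Zinc in AcOH–Et2O at −20 °C then removes one bromine through the zinc bromo-enolate, which is protonated at C4 on the face that electrophiles prefer. The proton thus takes the place that bromine took in the unselective or wrongly selective run, and the remaining bromine should end on the C11 face, giving 23. Since C5 is quaternary, the C4 epimers can also be interconverted through the enol (HBr, AcOH) without elimination, which gives a further handle.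

Step 6. The risk is that the basic diazomethane reagent enolises the methyl ketone, or that the alkoxide-bearing substrate adds sluggishly, so that carbene formation stalls and the hindered C–H insertion is never reached. The fallback sets out from 10 and comes back at 16, and it separates carbene generation from carbonyl addition. Wittig chloromethylenation with Ph3P=CHCl (from (chloromethyl)triphenylphosphonium chloride and KOt-Bu, in excess to cover the hydroxyl) gives the 1-chloroalkene F2 as an E/Z mixture. KN(SiMe3)2 in Et2O at rt then generates the same alkylidene carbene by α-elimination, which inserts into C6–H with retention. The alkoxide is acylated in the flask with pivaloyl chloride as before to give 16.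

Step 7. The risk is wrong site selectivity, dibromocarbene adding to the C1=C2 alkene of ring B (or to both alkenes) despite the pivalate. The fallback sets out from 16 and comes back at 20, and it switches ring B off electronically. i-Bu2AlH in CH2Cl2 at −78 °C cleaves the pivalate to the spirodienol F3, and MnO2 oxidises it to the spiro enone F4, whose electron-poor C1=C2 bond does not react with an electrophilic carbene. Base-free dibromocarbene transfer from PhHgCBr3 in benzene at 80 °C, which does not enolise the enone, gives the dibromocyclopropane F5, which opens at that temperature to the allylic dibromide enone F6. LiAlH4 then removes the allylic bromide and reduces the C3 ketone (1,2), which joins the route at 20.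

Further compounds
F1 | step 10 | 4,4-dibromo enone (gem-dibromide at C4 of 21) | CC1=CC(=O)C(Br)(Br)C(C)(C)[C@]12CCC(C)=C(Br)C2
F2 | step 6 | 1-chloroalkene from 10 (C9=CHCl, E/Z mixture, C3 epimers, C6 (S)) | CC1=CC(O)CC(C)(C)[C@@H]1CCC(C)=CCl
F3 | step 7 | spirodienol, (5R)-2,6,10,10-tetramethylspiro[4.5]deca-1,6-dien-8-ol (C3 epimers) | CC1=CC(O)CC(C)(C)[C@]12CCC(C)=C2
F4 | step 7 | spiro enone, (5R)-2,6,10,10-tetramethylspiro[4.5]deca-1,6-dien-8-one | CC1=CC(=O)CC(C)(C)[C@]12CCC(C)=C2
F5 | step 7 | dibromocyclopropane adduct of F4 across C9=C11 | CC1=CC(=O)CC(C)(C)[C@]12CCC3(C)C2C3(Br)Br
F6 | step 7 | ring-expanded allylic dibromide enone (C9=C10(Br), C11–Br, ring B enone) | CC1=CC(=O)CC(C)(C)[C@]12CCC(C)=C(Br)C2Br
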